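Ring A is disconnected at C6–C1 and C2–C3 into a four-carbon vinylketene (C3–C6, carrying H, methyl and prenyl) and a two-carbon aryl ethynyl ether that already holds ring B on its oxygen. The key step exploits the meta relationship of the C6 hydroxyl and the C2 aryloxy oxygen across unsubstituted C1. Heating 3-methyl-4-prenylcyclobutenone with the ring B ynol ether should assemble the tetrasubstituted ring A phenol, diaryl ether included, in one operation, leaving C1 as the only free ortho position for the ester carbon. The precursors are a racemic cyclobutenone, made by ketene–ethoxyacetylene cycloaddition, and a 2-ethynyloxy-3,5-dimethoxybenzyl TBS ether.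

Key step: step 9

Remark: ring A is numbered C1 (ester carbon), C2 (aryloxy), C3 (H), C4 (methyl), C5 (prenyl), C6 (hydroxyl); ArO stands for 2-(tert-butyldimethylsilyloxymethyl)-4,6-dimethoxyphenoxy.
Remark: the commercial ring B aldehyde carries bromine where the target has a methoxy group, so that branch opens with a copper-catalysed methoxylation.
Remark: C6–C1 and C2–C3 are made in the ketene–alkyne [2+2] event; the later six-electron closure only re-forms C5–C6, the bond broken when the cyclobutenone opens.
Remark: the ring B phenol is converted to its dichlorovinyl ether before the aldehyde is reduced and silylated, so no free ortho-hydroxybenzyl alcohol is handled.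

Step 1
Reactants: 1 5-methylhex-4-enoic acid
Product: 2 5-methylhex-4-enoyl chloride
Conditions: (COCl)2, cat. DMF, CH2Cl2, 0 °C to rt; evaporate, use crude
Reagents that add atoms: oxalyl chloride, O=C(Cl)C(=O)Cl
Why: Acyl chloride formation through the Vilsmeier-type chloroiminium from oxalyl chloride and DMF is mild enough to leave the trisubstituted olefin untouched, and all by-products are volatile.

Step 2
Reactants: 2 5-methylhex-4-enoyl chloride; 3 ethoxyacetylene
Product: 5 racemic 3-ethoxy-4-(3-methylbut-2-enyl)cyclobut-2-en-1-one, via prenylketene 4 (not isolated)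
Conditions: Et3N, 3 (2.5 equiv), Et2O, slow addition of 2, rt
Reagents that add atoms: none
Why: Dehydrochlorination gives prenylketene, which undergoes a ketene–alkyne [2+2] cycloaddition in which the unsubstituted, nucleophilic carbon of the ynol ether bonds to the ketene carbonyl carbon, placing ethoxy at C3 and prenyl at C4; slow addition keeps the ketene dilute so dimerisation is outrun, and the new C4 stereocenter is formed racemic and is of no consequence.

Step 3
Reactants: 5 racemic 3-ethoxy-4-(3-methylbut-2-enyl)cyclobut-2-en-1-one
Product: 7 racemic 3-methyl-4-(3-methylbut-2-enyl)cyclobut-2-en-1-one, via tertiary carbinol 6 (not isolated)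
Conditions: MeLi, Et2O, −78 °C; then 1 M HCl, THF, 0 °C to rt
Reagents that add atoms: methyllithium, [Li]C; water, O
Why: 1,2-Addition of MeLi to the vinylogous ester followed by acid hydrolysis of the enol ether with loss of the tertiary hydroxyl (Stork–Danheiser-type carbonyl transposition) moves the carbonyl to the former ethoxy carbon and leaves methyl on the enone β-carbon, while the racemic C4 center is untouched because enolisation toward it would create a cyclobutadiene.

Step 4
Reactants: 8 5-bromo-2-hydroxy-3-methoxybenzaldehyde
Product: 9 2-hydroxy-3,5-dimethoxybenzaldehyde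
Conditions: NaOMe (excess), CuBr (cat.), MeOH/DMF, 110 °C; then aq. HCl
Reagents that add atoms: sodium methoxide, [Na+].[O-]C
Why: Ullmann-type copper-catalysed methoxylation of aryl bromides with NaOMe is established for bromo-hydroxybenzaldehydes, which react as phenoxides (this also shields the aldehyde from Cannizzaro chemistry), and it installs the ring B methoxy group that the commercial aldehyde lacks.

Step 5
Reactants: 9 2-hydroxy-3,5-dimethoxybenzaldehyde; 10 trichloroethylene
Product: 12 2-[(E)-1,2-dichloroethenyloxy]-3,5-dimethoxybenzaldehyde, via dichloroacetylene 11 (not isolated)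
Conditions: K2CO3, DMF, 70 °C
Reagents that add atoms: none
Why: Carbonate-induced dehydrochlorination of trichloroethylene gives dichloroacetylene in low stationary concentration, and anti addition of the phenoxide across it delivers the (E)-1,2-dichlorovinyl aryl ether, a known phenol-to-dichlorovinyl-ether conversion.

Step 6
Reactants: 12 2-[(E)-1,2-dichloroethenyloxy]-3,5-dimethoxybenzaldehyde
Product: 13 {2-[(E)-1,2-dichloroethenyloxy]-3,5-dimethoxyphenyl}methanol
Conditions: NaBH4, MeOH/THF, 0 °C
Reagents that add atoms: none
Why: Borohydride reduction of the aromatic aldehyde is chemoselective because vinylic chlorides and aryl ethers are inert to NaBH4 at 0 °C.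

Step 7
Reactants: 13 {2-[(E)-1,2-dichloroethenyloxy]-3,5-dimethoxyphenyl}methanol
Product: 14 tert-butyl({2-[(E)-1,2-dichloroethenyloxy]-3,5-dimethoxyphenyl}methoxy)dimethylsilane
Conditions: TBSCl, imidazole, DMF, rt
Reagents that add atoms: tert-butyldimethylsilyl chloride, CC(C)(C)[Si](C)(C)Cl
Why: Imidazole-promoted silylation of the only hydroxyl in the molecule, a primary benzylic alcohol, gives a TBS ether that tolerates butyllithium, the thermal benzannulation and the later oxidations.

Step 8
Reactants: 14 tert-butyl({2-[(E)-1,2-dichloroethenyloxy]-3,5-dimethoxyphenyl}methoxy)dimethylsilane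
Product: 17 tert-butyl{[2-(ethynyloxy)-3,5-dimethoxyphenyl]methoxy}dimethylsilane, via aryloxy chloroalkyne 15 (not isolated), via lithium aryloxyacetylide 16 (not isolated)
Conditions: n-BuLi (2.3 equiv), THF, −78 to −40 °C; then sat. aq. NH4Cl, −78 °C; filter through basic alumina, use at once
Reagents that add atoms: none
Why: Butyllithium removes the vinylic proton with loss of LiCl to give the chloroalkyne, chlorine–lithium exchange then gives the acetylide (the standard dichlorovinyl ether route to ynol ethers), and cold protonation releases the terminal aryl ynol ether, which is used immediately because such alkynes oligomerise and hydrate on standing.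

Step 9
Reactants: 7 racemic 3-methyl-4-(3-methylbut-2-enyl)cyclobut-2-en-1-one; 17 tert-butyl{[2-(ethynyloxy)-3,5-dimethoxyphenyl]methoxy}dimethylsilane
Product: 22 5-ArO-3-methyl-2-(3-methylbut-2-enyl)phenol, via vinylketene 18 (not isolated), via aryloxy alkenylcyclobutenone 19 (not isolated), via dienylketene 20 (not isolated), via cyclohexadienone 21 (not isolated)
Conditions: 7 (1.3 equiv), PhMe, 80 °C then 110 °C, sealed tube; then K2CO3, MeOH, rt
Reagents that add atoms: none
Why: Conrotatory four-electron opening of 7 (prenyl rotating outward) gives vinylketene 18, whose ketene C=C adds the ynol ether by [2+2], the unsubstituted nucleophilic alkyne carbon bonding to the ketene carbonyl carbon (C6–C1) and the oxygen-bearing carbon to the ketene α-carbon (C2–C3), so that 19 is a 3-aryloxy-4-alkenylcyclobutenone. Reversible four-electron opening of 19 gives dienylketene 20, whose (Z)-configured isomer closes ring A by a thermally allowed disrotatory six-electron electrocyclisation that re-forms C5–C6, and the cyclohexa-2,4-dienone 21 tautomerises irreversibly to the phenol. The closest known reaction type is the Danheiser benzannulation of cyclobutenones with alkoxy- and siloxyacetylenes; an aryl ynol ether belongs to the same class and, having no β-hydrogen on an sp3 carbon, cannot fragment by a retro-ene path at these temperatures. No stereocenter remains, since the ring stereocenters of 7, 19 and 21 are racemic and are erased on aromatisation. The step needs regiocontrol in the [2+2] and chemoselectivity over the prenyl olefin, and both are secured by the oxygen lone pair, which polarises the alkyne and makes it far more ketenophilic than an unactivated trisubstituted alkene; the closing methanolysis returns any phenol that was acylated by the vinylketene.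

Step 10
Reactants: 22 5-ArO-3-methyl-2-(3-methylbut-2-enyl)phenol
Product: 23 6-ArO-2-hydroxy-4-methyl-3-(3-methylbut-2-enyl)benzaldehyde
Conditions: MgCl2, Et3N, (CH2O)n, THF, reflux; then dilute aq. HCl, 0 °C
Reagents that add atoms: paraformaldehyde (formaldehyde), C=O
Why: Magnesium-mediated ortho-formylation (Casnati–Skattebøl type) delivers formaldehyde from the magnesium phenoxide exclusively to an ortho carbon, and since C5 carries the prenyl group the only such site is C1; a second equivalent of formaldehyde then oxidises the hydroxymethyl intermediate by hydride transfer, and the para position C3 is not attacked under this chelation control.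

Step 11
Reactants: 23 6-ArO-2-hydroxy-4-methyl-3-(3-methylbut-2-enyl)benzaldehyde
Product: 24 6-ArO-2-hydroxy-4-methyl-3-(3-methylbut-2-enyl)benzoic acid
Conditions: NaClO2, NaH2PO4, 2-methyl-2-butene (large excess), t-BuOH/THF/H2O, 0 °C to rt
Reagents that add atoms: sodium chlorite, [Na+].[O-]Cl=O
Why: Pinnick oxidation converts the aldehyde to the acid under buffered conditions, the excess 2-methyl-2-butene intercepting HOCl so that the prenyl olefin and the electron-rich rings are spared, and the primary TBS ether is stable at this pH.

Step 12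
Reactants: 24 6-ArO-2-hydroxy-4-methyl-3-(3-methylbut-2-enyl)benzoic acid
Product: 25 methyl 6-ArO-2-hydroxy-4-methyl-3-(3-methylbut-2-enyl)benzoate
Conditions: TMSCHN2, PhMe/MeOH, 0 °C
Reagents that add atoms: trimethylsilyldiazomethane, C[Si](C)(C)C=[N+]=[N-]
Why: Trimethylsilyldiazomethane with methanol methylates the carboxylic acid rapidly, whereas the far less acidic phenol, hydrogen-bonded to the ortho carbonyl, is not alkylated in a brief reaction at 0 °C.

Step 13
Reactants: 25 methyl 6-ArO-2-hydroxy-4-methyl-3-(3-methylbut-2-enyl)benzoate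
Product: 26 methyl 2-hydroxy-6-[2-(hydroxymethyl)-4,6-dimethoxyphenoxy]-4-methyl-3-(3-methylbut-2-enyl)benzoate
Conditions: HF·pyridine, pyridine, THF, 0 °C to rt
Reagents that add atoms: none
Why: Fluoride cleavage of the primary silyl ether under buffered, non-basic conditions avoids the benzylic alkoxide that could attack the methyl ester across the diaryl ether (eight-membered lactonisation) and is too mild to cyclise the ortho-prenylphenol to a chroman.

Compound list
1 | 5-methylhex-4-enoic acid | CC(C)=CCCC(=O)O | starting material
2 | 5-methylhex-4-enoyl chloride | CC(C)=CCCC(=O)Cl | intermediate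
3 | ethoxyacetylene | CCOC#C | starting material
4 | prenylketene, 5-methylhexa-1,4-dien-1-one (not isolated) | CC(C)=CCC=C=O | intermediate
5 | racemic 3-ethoxy-4-(3-methylbut-2-enyl)cyclobut-2-en-1-one | CCOC1=CC(=O)C1CC=C(C)C | intermediate
6 | 3-ethoxy-1-methyl-4-(3-methylbut-2-enyl)cyclobut-2-en-1-ol, diastereomer mixture (not isolated) | CCOC1=CC(C)(O)C1CC=C(C)C | intermediate
7 | racemic 3-methyl-4-(3-methylbut-2-enyl)cyclobut-2-en-1-one | CC1=CC(=O)C1CC=C(C)C | intermediate
8 | 5-bromo-2-hydroxy-3-methoxybenzaldehyde | COc1cc(Br)cc(C=O)c1O | starting material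
9 | 2-hydroxy-3,5-dimethoxybenzaldehyde | COc1cc(OC)cc(C=O)c1O | intermediate
10 | trichloroethylene | ClC=C(Cl)Cl | starting material
11 | dichloroacetylene (not isolated) | ClC#CCl | intermediate
12 | 2-[(E)-1,2-dichloroethenyloxy]-3,5-dimethoxybenzaldehyde | COc1cc(OC)cc(C=O)c1O/C(Cl)=C\Cl | intermediate
13 | {2-[(E)-1,2-dichloroethenyloxy]-3,5-dimethoxyphenyl}methanol | COc1cc(OC)cc(CO)c1O/C(Cl)=C\Cl | intermediate
14 | tert-butyl({2-[(E)-1,2-dichloroethenyloxy]-3,5-dimethoxyphenyl}methoxy)dimethylsilane | COc1cc(OC)cc(CO[Si](C)(C)C(C)(C)C)c1O/C(Cl)=C\Cl | intermediate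
15 | tert-butyl{[2-(chloroethynyloxy)-3,5-dimethoxyphenyl]methoxy}dimethylsilane (not isolated) | COc1cc(OC)cc(CO[Si](C)(C)C(C)(C)C)c1OC#CCl | intermediate
16 | lithium acetylide of 17, {2-[2-(tert-butyldimethylsilyloxymethyl)-4,6-dimethoxyphenoxy]ethynyl}lithium (not isolated) | COc1cc(OC)cc(CO[Si](C)(C)C(C)(C)C)c1OC#C[Li] | intermediate
17 | tert-butyl{[2-(ethynyloxy)-3,5-dimethoxyphenyl]methoxy}dimethylsilane (2-(tert-butyldimethylsilyloxymethyl)-1-ethynyloxy-4,6-dimethoxybenzene) | C#COc1c(CO[Si](C)(C)C(C)(C)C)cc(OC)cc1OC | intermediate
18 | (3E)-3,7-dimethylocta-1,3,6-trien-1-one, vinylketene (not isolated) | O=C=C/C(C)=C/CC=C(C)C | intermediate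
19 | racemic 3-[2-(tert-butyldimethylsilyloxymethyl)-4,6-dimethoxyphenoxy]-4-[(2E)-6-methylhepta-2,5-dien-2-yl]cyclobut-2-en-1-one (not isolated) | O=C1C=C(Oc2c(CO[Si](C)(C)C(C)(C)C)cc(OC)cc2OC)C1/C(C)=C/CC=C(C)C | intermediate
20 | (3E,5E)-3-[2-(tert-butyldimethylsilyloxymethyl)-4,6-dimethoxyphenoxy]-5,9-dimethyldeca-1,3,5,8-tetraen-1-one, dienylketene with ketene and C5 cis across C3=C4 (not isolated) | O=C=C/C(Oc1c(CO[Si](C)(C)C(C)(C)C)cc(OC)cc1OC)=C\C(C)=C\CC=C(C)C | intermediate
21 | racemic 3-[2-(tert-butyldimethylsilyloxymethyl)-4,6-dimethoxyphenoxy]-5-methyl-6-(3-methylbut-2-enyl)cyclohexa-2,4-dien-1-one (not isolated) | O=C1C=C(Oc2c(CO[Si](C)(C)C(C)(C)C)cc(OC)cc2OC)C=C(C)C1CC=C(C)C | intermediate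
22 | 5-[2-(tert-butyldimethylsilyloxymethyl)-4,6-dimethoxyphenoxy]-3-methyl-2-(3-methylbut-2-enyl)phenol | CC(C)=CCc1c(C)cc(Oc2c(CO[Si](C)(C)C(C)(C)C)cc(OC)cc2OC)cc1O | intermediate
23 | 6-[2-(tert-butyldimethylsilyloxymethyl)-4,6-dimethoxyphenoxy]-2-hydroxy-4-methyl-3-(3-methylbut-2-enyl)benzaldehyde | O=Cc1c(Oc2c(CO[Si](C)(C)C(C)(C)C)cc(OC)cc2OC)cc(C)c(CC=C(C)C)c1O | intermediate
24 | 6-[2-(tert-butyldimethylsilyloxymethyl)-4,6-dimethoxyphenoxy]-2-hydroxy-4-methyl-3-(3-methylbut-2-enyl)benzoic acid | OC(=O)c1c(Oc2c(CO[Si](C)(C)C(C)(C)C)cc(OC)cc2OC)cc(C)c(CC=C(C)C)c1O | intermediate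
25 | methyl 6-[2-(tert-butyldimethylsilyloxymethyl)-4,6-dimethoxyphenoxy]-2-hydroxy-4-methyl-3-(3-methylbut-2-enyl)benzoate | COC(=O)c1c(Oc2c(CO[Si](C)(C)C(C)(C)C)cc(OC)cc2OC)cc(C)c(CC=C(C)C)c1O | intermediate
26 | methyl 2-hydroxy-6-[2-(hydroxymethyl)-4,6-dimethoxyphenoxy]-4-methyl-3-(3-methylbut-2-enyl)benzoate | COC(=O)c1c(Oc2c(CO)cc(OC)cc2OC)cc(C)c(CC=C(C)C)c1O | target

Total step count: 13.
Longest linear sequence: 10 steps (8 to 26 through steps 4 to 13); the cyclobutenone branch (steps 1 to 3) joins at step 9.

Steps most likely to fail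

1. Step 9. The terminal aryloxyacetylene may be consumed by oligomerisation or adventitious hydration faster than it captures the vinylketene, which would then dimerise. The fallback carries the alkyne in a C-silylated, storable form and removes the silicon after ring A exists. It sets out from 14: the acetylide 16 is generated as in step 8 and quenched with Me3SiCl instead of a proton source to give tert-butyl{[3,5-dimethoxy-2-(trimethylsilylethynyloxy)phenyl]methoxy}dimethylsilane F1, which can be chromatographed and stored. Heating F1 with 7 (PhMe, 110 °C) should give, with unchanged regiochemistry because the silicon-bearing carbon remains the nucleophilic one, 5-[2-(tert-butyldimethylsilyloxymethyl)-4,6-dimethoxyphenoxy]-3-methyl-2-(3-methylbut-2-enyl)-6-(trimethylsilyl)phenol F2. Ipso-protodesilylation of this doubly oxygen-activated arylsilane (TFA, 2 equiv, CH2Cl2, −20 °C) comes back to the route at 22.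

2. Step 10. Electrophilic attack at the crowded C1 may be slow, so that the hydroxymethyl stage condenses with a second phenol or stalls before the hydride transfer. The fallback separates carbon delivery from oxidation. It sets out from 22: boron-templated ortho-hydroxymethylation (PhB(OH)2, paraformaldehyde, cat. EtCO2H, PhMe, reflux with water removal) traps the single formaldehyde unit intramolecularly as 5-[2-(tert-butyldimethylsilyloxymethyl)-4,6-dimethoxyphenoxy]-7-methyl-8-(3-methylbut-2-enyl)-2-phenyl-4H-1,3,2-benzodioxaborine F3. Transesterification with propane-1,3-diol (THF, rt) releases 3-[2-(tert-butyldimethylsilyloxymethyl)-4,6-dimethoxyphenoxy]-2-(hydroxymethyl)-5-methyl-6-(3-methylbut-2-enyl)phenol F4. Oxidation of the benzylic alcohol with MnO2 (CH2Cl2, rt) comes back to the route at 23.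

3. Step 11. Electrophilic chlorine species released from chlorite may attack the prenyl double bond or the electron-rich ring B before the scavenger intercepts them, aggravated by slow oxidation of the hindered, hydrogen-bonded aldehyde. The fallback avoids chlorine-based oxidants and the free acid altogether. It sets out from 23 and uses carbene-catalysed oxidative esterification (1,4-dimethyl-1,2,4-triazolium iodide as precatalyst, DBU, 3,3',5,5'-tetra-tert-butyldiphenoquinone, MeOH/THF, rt), which passes through an acyl azolium that methanol intercepts. It comes back to the route at 25, skipping 24 and step 12, and forms no compound outside the list (F0).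

Further compounds
F1 | step 9 | tert-butyl{[3,5-dimethoxy-2-(trimethylsilylethynyloxy)phenyl]methoxy}dimethylsilane | C[Si](C)(C)C#COc1c(CO[Si](C)(C)C(C)(C)C)cc(OC)cc1OC
F2 | step 9 | 5-[2-(tert-butyldimethylsilyloxymethyl)-4,6-dimethoxyphenoxy]-3-methyl-2-(3-methylbut-2-enyl)-6-(trimethylsilyl)phenol | CC(C)=CCc1c(C)cc(Oc2c(CO[Si](C)(C)C(C)(C)C)cc(OC)cc2OC)c([Si](C)(C)C)c1O
F3 | step 10 | 5-[2-(tert-butyldimethylsilyloxymethyl)-4,6-dimethoxyphenoxy]-7-methyl-8-(3-methylbut-2-enyl)-2-phenyl-4H-1,3,2-benzodioxaborine | CC(C)=CCc1c(C)cc(Oc3c(CO[Si](C)(C)C(C)(C)C)cc(OC)cc3OC)c2COB(c4ccccc4)Oc12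
F4 | step 10 | 3-[2-(tert-butyldimethylsilyloxymethyl)-4,6-dimethoxyphenoxy]-2-(hydroxymethyl)-5-methyl-6-(3-methylbut-2-enyl)phenol | OCc1c(Oc2c(CO[Si](C)(C)C(C)(C)C)cc(OC)cc2OC)cc(C)c(CC=C(C)C)c1O
F0 | step 11 | none | none
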